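**Strategy.** The route rests on disconnecting ring B at two neighbouring positions (chromene numbering): the aryl ether bond O1–C8a of the 2H-chromene and the C8–C(=O) bond of the benzophenone. Both are made in one operation from an aryne spanning C8–C8a. A lithium tertiary alkoxide, tethered through a Z-alkenyl side chain at C4a, adds to C8a and closes the pyran ring. The aryllithium left at C8, flanked by O1 and the C7 oxygen, is acylated by the ring A ester. The precursor is an acyclic (Z)-4-aryl-2-methylbut-3-en-2-ol carrying bromine at C8 and fluorine at C8a as the aryne source; the second fragment is methyl 2-prenyl-3,5-bis(methoxymethoxy)benzoate.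

Key step: step 9

Assumption: 5-fluorobenzene-1,3-diol, methyl 3,5-dihydroxybenzoate, 2-methylbut-3-yn-2-ol and tributyl(3-methylbut-2-en-1-yl)stannane are taken as commercial. The target is achiral, so the only stereochemical element on the way is the Z double bond of 7, which becomes the ring C3=C4 bond.

**Step 1**
Reactants: 1 5-fluorobenzene-1,3-diol
Product: 2 1-fluoro-3,5-bis(methoxymethoxy)benzene
Conditions: MOMCl (2.5 equiv), iPr2NEt (3 equiv), CH2Cl2, 0 °C to rt
Reagents that add atoms: chloromethyl methyl ether (MOMCl), COCCl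
Why: O-alkylation of both phenols (acetal-type protection) should give ethers that withstand organolithium reagents and can all be removed together at the end.

**Step 2**
Reactants: 2 1-fluoro-3,5-bis(methoxymethoxy)benzene
Product: 3 1-fluoro-2-iodo-3,5-bis(methoxymethoxy)benzene
Conditions: NIS (1.05 equiv), MeCN, 0 °C to rt, dark
Reagents that add atoms: N-iodosuccinimide (NIS), O=C1CCC(=O)N1I
Why: Electrophilic aromatic iodination should take place para to one alkoxy group and ortho to the other, beside the small fluorine, because the position between the two methoxymethoxy groups is shielded as in other resorcinol diethers.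

**Step 3**
Reactants: 3 1-fluoro-2-iodo-3,5-bis(methoxymethoxy)benzene
Product: 4 1-bromo-2-fluoro-3-iodo-4,6-bis(methoxymethoxy)benzene
Conditions: NBS (1.05 equiv), MeCN, rt
Reagents that add atoms: N-bromosuccinimide (NBS), O=C1CCC(=O)N1Br
Why: A second electrophilic aromatic halogenation with the more reactive NBS should go to the remaining position ortho to fluorine and para to an alkoxy group, again avoiding the site between the two ethers.

**Step 4**
Reactants: 4 1-bromo-2-fluoro-3-iodo-4,6-bis(methoxymethoxy)benzene; 5 2-methylbut-3-yn-2-ol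
Product: 6 4-[3-bromo-2-fluoro-4,6-bis(methoxymethoxy)phenyl]-2-methylbut-3-yn-2-ol
Conditions: Pd(PPh3)2Cl2 (3 mol%), CuI (5 mol%), Et3N, THF, 40 °C
Reagents that add atoms: none
Why: Sonogashira coupling should be selective for the C–I bond, whose oxidative addition is much faster than that of the C–Br bond.

**Step 5**
Reactants: 6 4-[3-bromo-2-fluoro-4,6-bis(methoxymethoxy)phenyl]-2-methylbut-3-yn-2-ol
Product: 7 (Z)-4-[3-bromo-2-fluoro-4,6-bis(methoxymethoxy)phenyl]-2-methylbut-3-en-2-ol
Conditions: H2 (1 atm), Pd/CaCO3 poisoned with Pb(OAc)2 (Lindlar catalyst), quinoline, EtOAc, rt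
Reagents that add atoms: none
Why: Lindlar semihydrogenation delivers both hydrogens to the same face of the alkyne and so should set the Z geometry, while the poisoned catalyst leaves the aryl bromide and fluoride alone.

**Step 6**
Reactants: 8 methyl 3,5-dihydroxybenzoate
Product: 9 methyl 3,5-bis(methoxymethoxy)benzoate
Conditions: MOMCl (2.5 equiv), iPr2NEt (3 equiv), CH2Cl2, 0 °C to rt
Reagents that add atoms: chloromethyl methyl ether (MOMCl), COCCl
Why: The same phenol O-alkylation as in step 1 puts the ring A hydroxyls in the same protecting group as those of ring B.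

**Step 7**
Reactants: 9 methyl 3,5-bis(methoxymethoxy)benzoate
Product: 10 methyl 2-bromo-3,5-bis(methoxymethoxy)benzoate
Conditions: NBS (1.05 equiv), MeCN, rt
Reagents that add atoms: N-bromosuccinimide (NBS), O=C1CCC(=O)N1Br
Why: Electrophilic aromatic bromination of 3,5-dialkoxybenzoates should occur at C2, para to one alkoxy group and next to the ester, not at the hindered C4 between the two ethers.

**Step 8**
Reactants: 10 methyl 2-bromo-3,5-bis(methoxymethoxy)benzoate; 11 tributyl(3-methylbut-2-en-1-yl)stannane
Product: 12 methyl 3,5-bis(methoxymethoxy)-2-(3-methylbut-2-en-1-yl)benzoate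
Conditions: Pd(PPh3)4 (5 mol%), DMF, 90 °C
Reagents that add atoms: none
Why: Stille coupling of the aryl bromide, activated by the ortho ester, should give the linear prenyl arene because the allylpalladium intermediate reductively eliminates at its less hindered terminus.

**Step 9**
Reactants: 7 (Z)-4-[3-bromo-2-fluoro-4,6-bis(methoxymethoxy)phenyl]-2-methylbut-3-en-2-ol; 12 methyl 3,5-bis(methoxymethoxy)-2-(3-methylbut-2-en-1-yl)benzoate
Product: 17 [5,7-bis(methoxymethoxy)-2,2-dimethyl-2H-chromen-8-yl][3,5-bis(methoxymethoxy)-2-(3-methylbut-2-en-1-yl)phenyl]methanone, via lithium alkoxide 13 (not isolated), via fluoroaryllithium 14 (not isolated), via aryne 15 (not isolated), via 8-lithiochromene 16 (not isolated)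
Conditions: MeLi (1.0 equiv), THF (0.02 M), −78 °C; t-BuLi (2.0 equiv), −78 °C; warm to −20 °C; then 12 (1.2 equiv), −78 °C to 0 °C; H2O
Reagents that add atoms: none
Why: MeLi forms the lithium alkoxide 13, bromine–lithium exchange with t-BuLi gives the 2-fluoroaryllithium 14, and on warming this loses LiF to the aryne 15 (C8–C8a), whose C8a takes up the tethered alkoxide to leave the aryllithium 16 at C8, which attacks the ester carbonyl of 12 and expels methoxide. The closest known reaction types are aryne generation from ortho-haloaryllithiums, intramolecular addition of alkoxides to arynes, and nucleophile–aryne–electrophile three-component coupling. The pyran ring closes in a 6-exo-dig mode, the oxygen attacking the in-plane π bond of the aryne, which the Z geometry of the side-chain double bond places within reach. No stereocenter is formed, and the Z alkene of 7 becomes the ring C3=C4 bond. The step needs addition at C8a and not at C8, which is secured twice: the tether cannot reach C8, and the inductively withdrawing C7 oxygen beside the triple bond favours attack at the distal carbon so that the carbanion develops next to that oxygen. It also needs the alkoxide to outrun intermolecular additions to the aryne, which high dilution and the exact amount of t-BuLi (none left when the aryne forms) should secure, while the doubly ortho-oxygenated aryllithium and the ortho-substituted ester should stop the acylation at the ketone.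

**Step 10**
Reactants: 17 [5,7-bis(methoxymethoxy)-2,2-dimethyl-2H-chromen-8-yl][3,5-bis(methoxymethoxy)-2-(3-methylbut-2-en-1-yl)phenyl]methanone
Product: 18 [3,5-dihydroxy-2-(3-methylbut-2-en-1-yl)phenyl](5,7-dihydroxy-2,2-dimethyl-2H-chromen-8-yl)methanone
Conditions: HCl (3 M aq), MeOH, rt to 40 °C
Reagents that add atoms: none
Why: Acid-catalysed acetal exchange with methanol should free all four phenols under conditions mild enough for the prenyl group and the chromene double bond.

**Compound list**
1 | 5-fluorobenzene-1,3-diol | Oc1cc(O)cc(F)c1 | starting material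
2 | 1-fluoro-3,5-bis(methoxymethoxy)benzene | COCOc1cc(F)cc(OCOC)c1 | intermediate
3 | 1-fluoro-2-iodo-3,5-bis(methoxymethoxy)benzene | COCOc1cc(OCOC)c(I)c(F)c1 | intermediate
4 | 1-bromo-2-fluoro-3-iodo-4,6-bis(methoxymethoxy)benzene | COCOc1cc(OCOC)c(I)c(F)c1Br | intermediate
5 | 2-methylbut-3-yn-2-ol | CC(C)(O)C#C | starting material
6 | 4-[3-bromo-2-fluoro-4,6-bis(methoxymethoxy)phenyl]-2-methylbut-3-yn-2-ol | CC(C)(O)C#Cc1c(F)c(Br)c(OCOC)cc1OCOC | intermediate
7 | (Z)-4-[3-bromo-2-fluoro-4,6-bis(methoxymethoxy)phenyl]-2-methylbut-3-en-2-ol | CC(C)(O)/C=C\c1c(F)c(Br)c(OCOC)cc1OCOC | intermediate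
8 | methyl 3,5-dihydroxybenzoate | COC(=O)c1cc(O)cc(O)c1 | starting material
9 | methyl 3,5-bis(methoxymethoxy)benzoate | COCOc1cc(OCOC)cc(C(=O)OC)c1 | intermediate
10 | methyl 2-bromo-3,5-bis(methoxymethoxy)benzoate | COCOc1cc(OCOC)c(Br)c(C(=O)OC)c1 | intermediate
11 | tributyl(3-methylbut-2-en-1-yl)stannane | CCCC[Sn](CCCC)(CCCC)CC=C(C)C | starting material
12 | methyl 3,5-bis(methoxymethoxy)-2-(3-methylbut-2-en-1-yl)benzoate | COCOc1cc(OCOC)c(CC=C(C)C)c(C(=O)OC)c1 | intermediate
13 | lithium (Z)-4-[3-bromo-2-fluoro-4,6-bis(methoxymethoxy)phenyl]-2-methylbut-3-en-2-olate | [Li]OC(C)(C)/C=C\c1c(F)c(Br)c(OCOC)cc1OCOC | intermediate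
14 | lithium (Z)-4-[2-fluoro-3-lithio-4,6-bis(methoxymethoxy)phenyl]-2-methylbut-3-en-2-olate | [Li]OC(C)(C)/C=C\c1c(F)c([Li])c(OCOC)cc1OCOC | intermediate
15 | lithium (Z)-4-[2,3-didehydro-4,6-bis(methoxymethoxy)phenyl]-2-methylbut-3-en-2-olate (aryne) | [Li]OC(C)(C)/C=C\C1=C(OCOC)C=C(OCOC)C#C1 | intermediate
16 | 8-lithio-5,7-bis(methoxymethoxy)-2,2-dimethyl-2H-chromene | [Li]c1c(OCOC)cc(OCOC)c2C=CC(C)(C)Oc12 | intermediate
17 | [5,7-bis(methoxymethoxy)-2,2-dimethyl-2H-chromen-8-yl][3,5-bis(methoxymethoxy)-2-(3-methylbut-2-en-1-yl)phenyl]methanone | CC(C)=CCc1c(OCOC)cc(OCOC)cc1C(=O)c1c(OCOC)cc(OCOC)c2c1OC(C)(C)C=C2 | intermediate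
18 | [3,5-dihydroxy-2-(3-methylbut-2-en-1-yl)phenyl](5,7-dihydroxy-2,2-dimethyl-2H-chromen-8-yl)methanone | CC(C)=CCc1c(O)cc(O)cc1C(=O)c1c(O)cc(O)c2c1OC(C)(C)C=C2 | target

**Step count.** Total: 10 steps. Longest linear sequence: 7 steps (steps 1, 2, 3, 4, 5, 9, 10).

**Steps most likely to fail**

Step 9. The aryne may be consumed by intermolecular addition of the aryllithium 14 before the lithium alkoxide closes the ring, or the acylation of the hindered aryllithium may stall. The fallback avoids the aryne; it sets out from 7 and 12 and comes back at 17. Alkoxide formation and bromine–lithium exchange on 7 would be run as before but held at −100 °C, where the 2-fluoroaryllithium keeps its fluoride. Addition of 12 at that temperature should give the fluoro ketone {2-fluoro-3-[(Z)-3-hydroxy-3-methylbut-1-en-1-yl]-4,6-bis(methoxymethoxy)phenyl}[3,5-bis(methoxymethoxy)-2-(3-methylbut-2-en-1-yl)phenyl]methanone F1. KOtBu in THF (0 °C to rt) should then close the pyran ring by intramolecular nucleophilic aromatic substitution of the fluoride, now activated by the ortho ketone, to give 17.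

Step 5. Over-reduction to the alkane, hydrogenolysis of the C–Br bond, or Z-to-E isomerisation of the electron-rich styrene may erode the material. The fallback builds the Z alkene by olefination; it sets out from 4 and comes back at 7. Iodine–magnesium exchange on 4 (i-PrMgCl·LiCl, THF, −40 °C, selective for iodine over bromine) and quenching with DMF should give 3-bromo-2-fluoro-4,6-bis(methoxymethoxy)benzaldehyde F2. Still–Gennari olefination ((CF3CH2O)2P(O)CH2CO2Me, KN(SiMe3)2, 18-crown-6, THF, −78 °C) should give methyl (Z)-3-[3-bromo-2-fluoro-4,6-bis(methoxymethoxy)phenyl]prop-2-enoate F3. Double 1,2-addition of MeMgBr in the presence of CeCl3 (THF, −78 to 0 °C) should then give 7.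

Step 10. Acid may add the freed ortho phenol or methanol across the prenyl double bond (chroman formation) in competition with acetal cleavage. The fallback removes the protecting groups without Brønsted acid; it sets out from 17 and comes back at 18. Me3SiOTf and 2,2'-bipyridyl in CH2Cl2 at 0 °C should convert each aryl methoxymethyl ether into the aryl silyl ether, giving [5,7-bis(trimethylsilyloxy)-2,2-dimethyl-2H-chromen-8-yl][3,5-bis(trimethylsilyloxy)-2-(3-methylbut-2-en-1-yl)phenyl]methanone F4. Hydrolysis with water at rt should then release 18.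

**Further compounds**
F1 | step 9 | {2-fluoro-3-[(Z)-3-hydroxy-3-methylbut-1-en-1-yl]-4,6-bis(methoxymethoxy)phenyl}[3,5-bis(methoxymethoxy)-2-(3-methylbut-2-en-1-yl)phenyl]methanone | CC(C)=CCc1c(OCOC)cc(OCOC)cc1C(=O)c1c(F)c(/C=C\C(C)(C)O)c(OCOC)cc1OCOC
F2 | step 5 | 3-bromo-2-fluoro-4,6-bis(methoxymethoxy)benzaldehyde | O=Cc1c(F)c(Br)c(OCOC)cc1OCOC
F3 | step 5 | methyl (Z)-3-[3-bromo-2-fluoro-4,6-bis(methoxymethoxy)phenyl]prop-2-enoate | COC(=O)/C=C\c1c(F)c(Br)c(OCOC)cc1OCOC
F4 | step 10 | [5,7-bis(trimethylsilyloxy)-2,2-dimethyl-2H-chromen-8-yl][3,5-bis(trimethylsilyloxy)-2-(3-methylbut-2-en-1-yl)phenyl]methanone | CC(C)=CCc1c(O[Si](C)(C)C)cc(O[Si](C)(C)C)cc1C(=O)c1c(O[Si](C)(C)C)cc(O[Si](C)(C)C)c2c1OC(C)(C)C=C2
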